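The number I carry through this flask is a concentration of coupling partner, 0.206 M: the crossover concentration, which is 0.099 /M²/s divided by the product of 3.2 /M and 0.15 /M²/s.

    starting material + catalyst ⇌ catalyst + intermediate (K1 = 1.5, k1 = 0.011 /M/s)
    coupling partner + catalyst + intermediate ⇌ catalyst + target (K2 = 3.2 /M, k2 = 0.099 /M²/s)
    coupling partner → decomposed reagent (k3 = 5.3 × 10⁻⁷ /s)
    coupling partner + catalyst + target → catalyst + over-reaction product (k4 = 0.15 /M²/s)

| flask | starting material | coupling partner | catalyst | time | remark |
|---|---|---|---|---|---|
| east | 0.10 M (fed, over 5.00 d) | 0.300 M | 0.50 mM | 5.0 d | a stirred flask in which starting material is dosed at a steady rate over 5.00 d without added volume, worked up at 5.0 d |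
| south-east | 0.10 M | 0.300 M | 0.50 mM | 5.0 d | everything together in a closed stirred flask, run for 5.0 d |
| west | 0.10 M | 0.300 M (fed, over 5.00 d) | 0.50 mM | 5.0 d | a stirred flask in which coupling partner is dosed at a steady rate over 5.00 d without added volume, worked up at 5.0 d |
| north | 0.10 M | 0.300 M | 0.50 mM |  | a single well-mixed tank run continuously and read at steady state, 5.0 d in it on average |

* the set-up with the highest amount of intermediate at the outlet or at the end, in percent of the starting material put in ("none" if the first two lie within 2 percentage points) (east / south-east / west / north / none)
* amount of intermediate at the outlet or at the end, in percent of the starting material put in, east
* amount of intermediate at the outlet or at the end, in percent of the starting material put in, south-east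
* amount of intermediate at the outlet or at the end, in percent of the starting material put in, west
* amount of intermediate at the outlet or at the end, in percent of the starting material put in, north

Target has two exits. It returns to intermediate at a rate that does not depend on the coupling partner, and it goes on to over-reaction product in proportion to the coupling partner concentration B. The two exits are equal at the crossover. If target stays in balance, the ratio of target to intermediate is r = K·B/(1 + B/crossover), with K the equilibrium constant of the coupling step. The drain on intermediate is then d = (over-reaction constant)·(catalyst)·B·r. It is second order in B well below the crossover and first order well above it.

I compare south-east with west, which differ in how the coupling partner arrives. South-east opens at 0.300 M, above the crossover, and I take 0.225 M as its mean. For west I take 0.150 M, the mean of what has been fed. These give r = 0.344 and 0.278, and drains of 0.502 /d and 0.270 /d, so west's drain is about half of south-east's.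

Taking the first step as balanced, an assumption of my reckoning, I give intermediate a share s of the pool of starting material, intermediate and target, 0.497 in south-east and 0.514 in west. I let the pool drain at s·d after a lag of 1.26 d, the relaxation time of the first step. I commit to 19.6% for south-east and 30.6% for west, and I leave east and north unreckoned.

The forecast gives 24.5% east, 24% south-east, 26.5% west and 20.5% north, naming west as best on the ground that “Slow dosing of coupling partner holds the intermediate near its equilibrium pool”; it stands above me for south-east and below me for west.

The simulation gives west as best, with 23.0% east, 22.5% south-east, 28.5% west and 20.3% north. West's coupling partner never stood above 0.200 M, below the crossover. With 66.7% of its charge left at 5.00 d, the crossover gives a target-to-intermediate ratio of 0.325, and west reads 0.341. East's neighbour, charged with 0.40 M of starting material, ends with 0.0990 M of coupling partner, which gives a ratio of 0.214, and that neighbour reads 0.203.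

The constants used here were set for the occasion; the result is computed.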